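**Retrosynthetic overview**

1. Ring lettering and the feature used: ring A is the para-phenylene on carbinol C7; ring B carries C8H2 at B1, the ether oxygen at B2 and OH at B3; ring C is the meta-phenylene (ether oxygen at C1, CH2CH2 at C3); ring D is the catechol ring. Position 6 of ring C (ortho to C1, para to the chain) is a plain C–H in the target, so it can hold a nitro group that activates a C1–F bond and is deleted afterwards.
2. Last ring-forming bond: the B2–O–C1 (ring C) diaryl ether, closed as the 18-membered ring by SNAr of the B2 phenoxide on a 3-fluoro-4-nitrophenyl ring C; then NO2 to NH2 to H, desilylation and debenzylation.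
3. The CH2–CH2 bridge between rings C and D: Wittig reaction of a (3-fluoro-4-nitrobenzyl)phosphonium ylide with a ring D aldehyde, then chemoselective alkene hydrogenation.
4. C7–C8: ring B benzylzinc plus ring A aldehyde, oxidation and asymmetric transfer hydrogenation, which sets (S)-C7. The D–O–A ether comes from SNAr of a dibenzyl gallate phenol on 4-fluorobenzaldehyde.
5. Ring order: the four arenes are bought; the 18-membered macrocycle is the only ring formed (step 17). Protecting groups: benzyl on three phenols, 4-methoxybenzyl (PMB) on B2, TBS on C7.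

Key step: step 17

Remark: rotation of the arene rings within the 18-membered ring is assumed to be fast, so that C7 is the only stereogenic element to be controlled.

**Route**

Step 1
Reactants: 1 methyl gallate
Product: 2 methyl 3,4-bis(benzyloxy)-5-hydroxybenzoate
Conditions: BnBr (2.05 equiv), K2CO3 (2.2 equiv), DMF, rt; chromatography
Reagents that add atoms: benzyl bromide, BrCc1ccccc1
Why: Williamson etherification under stoichiometric control: the 4-OH para to the ester is the most acidic and is benzylated first, the two remaining hydroxyls are equivalent, so the second benzylation can give only the 3,4-dibenzyl ether, which should be separable from mono- and tribenzylated material.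

Step 2
Reactants: 2 methyl 3,4-bis(benzyloxy)-5-hydroxybenzoate; 3 4-fluorobenzaldehyde
Product: 4 methyl 3,4-bis(benzyloxy)-5-(4-formylphenoxy)benzoate
Conditions: K2CO3, DMF, 110 °C
Reagents that add atoms: none
Why: Nucleophilic aromatic substitution (SNAr): the phenoxide of 2 displaces fluoride para to the formyl group, which stabilises the Meisenheimer intermediate, while the ester and benzyl ethers are inert to carbonate.

Step 3
Reactants: 5 2,3-dihydroxybenzaldehyde
Product: 7 3-(benzyloxy)-2-hydroxybenzaldehyde, via disodium 3-formylbenzene-1,2-diolate 6 (not isolated)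
Conditions: NaH (2.2 equiv), DMSO, rt; BnBr (1.0 equiv); then 1 M HCl
Reagents that add atoms: sodium hydride, [Na+].[H-] (sodium of 6); benzyl bromide, BrCc1ccccc1
Why: Williamson etherification of the dianion: the 2-phenoxide is delocalised into and chelated by the ortho formyl group, so the 3-phenoxide is the more nucleophilic site and takes the single equivalent of benzyl bromide.

Step 4
Reactants: 7 3-(benzyloxy)-2-hydroxybenzaldehyde
Product: 8 3-(benzyloxy)-2-(4-methoxybenzyloxy)benzaldehyde
Conditions: PMBCl, K2CO3, DMF, 60 °C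
Reagents that add atoms: 4-methoxybenzyl chloride, COc1ccc(CCl)cc1
Why: Williamson etherification of the remaining hydrogen-bonded phenol; the PMB ether is chosen because it can later be removed oxidatively beside benzyl and silyl ethers.

Step 5
Reactants: 8 3-(benzyloxy)-2-(4-methoxybenzyloxy)benzaldehyde
Product: 9 [3-(benzyloxy)-2-(4-methoxybenzyloxy)phenyl]methanol
Conditions: NaBH4, MeOH/THF, 0 °C
Reagents that add atoms: none
Why: Borohydride reduction of the aldehyde to the benzylic alcohol; the ethers are untouched.

Step 6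
Reactants: 9 [3-(benzyloxy)-2-(4-methoxybenzyloxy)phenyl]methanol
Product: 11 1-(benzyloxy)-3-(chloromethyl)-2-(4-methoxybenzyloxy)benzene, via benzylic mesylate 10 (not isolated)
Conditions: MsCl, Et3N, LiCl, THF, 0 °C to rt
Reagents that add atoms: methanesulfonyl chloride, CS(=O)(=O)Cl (sulfonyl group of 10); lithium chloride, [Li+].[Cl-] (chlorine of 11)
Why: Mesylation followed by SN2 displacement by chloride, a base-buffered route to the benzylic chloride that avoids the acid which would cleave the aryl PMB ether.

Step 7
Reactants: 11 1-(benzyloxy)-3-(chloromethyl)-2-(4-methoxybenzyloxy)benzene; 4 methyl 3,4-bis(benzyloxy)-5-(4-formylphenoxy)benzoate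
Product: 13 methyl 3,4-bis(benzyloxy)-5-{4-[(1RS)-2-[3-(benzyloxy)-2-(4-methoxybenzyloxy)phenyl]-1-hydroxyethyl]phenoxy}benzoate (racemic C7 carbinol), via benzylzinc chloride 12 (not isolated)
Conditions: Zn dust, LiCl, THF, rt; then 4, 0 °C to rt; aq. NH4Cl
Reagents that add atoms: zinc, [Zn] (metal of 12)
Why: LiCl-promoted insertion of zinc into the benzylic chloride gives a benzylzinc reagent that undergoes 1,2-addition to the aryl aldehyde but not to the methyl ester; the carbinol centre forms as a racemate and is reset in steps 8 and 9.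

Step 8
Reactants: 13 racemic C7 carbinol
Product: 14 methyl 3,4-bis(benzyloxy)-5-{4-[[3-(benzyloxy)-2-(4-methoxybenzyloxy)phenyl]acetyl]phenoxy}benzoate (C7 ketone)
Conditions: Dess–Martin periodinane, CH2Cl2, rt
Reagents that add atoms: none
Why: Dess–Martin oxidation of the secondary alcohol to the deoxybenzoin under near-neutral conditions that leave the benzylic ethers alone.

Step 9
Reactants: 14 C7 ketone
Product: 15 methyl 3,4-bis(benzyloxy)-5-{4-[(1S)-2-[3-(benzyloxy)-2-(4-methoxybenzyloxy)phenyl]-1-hydroxyethyl]phenoxy}benzoate ((S)-C7 carbinol)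
Conditions: RuCl[(S,S)-TsDPEN](p-cymene) (cat.), HCO2H/Et3N (5:2), DMF, 40 °C
Reagents that add atoms: none
Why: Noyori asymmetric transfer hydrogenation: hydride is delivered through the outer-sphere Ru–H/N–H transition state in which the carbonyl-bound ring A lies against the p-cymene ligand, so the (S,S)-ligand should give the (S)-carbinol in the same sense in which acetophenone gives (S)-1-phenylethanol (ring A outranks C8H2 just as phenyl outranks methyl).

Step 10
Reactants: 15 (S)-C7 carbinol
Product: 16 methyl 3,4-bis(benzyloxy)-5-{4-[(1S)-2-[3-(benzyloxy)-2-(4-methoxybenzyloxy)phenyl]-1-(tert-butyldimethylsilyloxy)ethyl]phenoxy}benzoate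
Conditions: TBSCl, imidazole, DMF, rt to 40 °C
Reagents that add atoms: tert-butyldimethylsilyl chloride, CC(C)(C)[Si](C)(C)Cl
Why: Silylation of the secondary alcohol (Corey protocol) so that C7–O survives hydride reduction, MnO2 and the later basic steps; the bond to the stereocentre is not touched.

Step 11
Reactants: 16 TBS ether methyl ester
Product: 17 ring D benzylic alcohol [3,4-bis(benzyloxy)-5-{4-[(1S)-2-[3-(benzyloxy)-2-(4-methoxybenzyloxy)phenyl]-1-(tert-butyldimethylsilyloxy)ethyl]phenoxy}phenyl]methanol
Conditions: iBu2AlH (2.5 equiv), CH2Cl2, −78 to 0 °C; aq. potassium sodium tartrate (KNaC4H4O6)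
Reagents that add atoms: none
Why: Hydride reduction of the methyl ester to the primary benzylic alcohol at low temperature; silyl and benzylic ethers are stable to iBu2AlH.

Step 12
Reactants: 17 ring D benzylic alcohol
Product: 18 ring D aldehyde 3,4-bis(benzyloxy)-5-{4-[(1S)-2-[3-(benzyloxy)-2-(4-methoxybenzyloxy)phenyl]-1-(tert-butyldimethylsilyloxy)ethyl]phenoxy}benzaldehyde
Conditions: MnO2 (activated, excess), CH2Cl2, rt
Reagents that add atoms: none
Why: Selective MnO2 oxidation of the primary benzylic alcohol, which stops at the aldehyde and does not affect the protected C7 carbinol.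

Step 13
Reactants: 19 4-(bromomethyl)-2-fluoro-1-nitrobenzene
Product: 20 (3-fluoro-4-nitrobenzyl)triphenylphosphonium bromide
Conditions: PPh3, toluene, 80 °C
Reagents that add atoms: triphenylphosphine, c1ccc(cc1)P(c1ccccc1)c1ccccc1
Why: SN2 quaternisation of triphenylphosphine by the benzylic bromide, far faster than attack at the aryl fluoride; the salt should precipitate from toluene.

Step 14
Reactants: 18 ring D aldehyde; 20 (3-fluoro-4-nitrobenzyl)triphenylphosphonium bromide
Product: 22 nitrostilbene (E/Z mixture expected) in which ring D is joined through CH=CH to the 3-fluoro-4-nitrophenyl ring C, via phosphorus ylide 21 (not isolated)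
Conditions: K2CO3, 18-crown-6 (cat.), CH2Cl2, rt to reflux
Reagents that add atoms: none
Why: Wittig olefination: the nitro-stabilised ylide forms with carbonate under phase-transfer conditions mild enough to spare the activated C–F bond, and the alkene geometry is irrelevant because the double bond is saturated in the next step.

Step 15
Reactants: 22 nitrostilbene
Product: 23 bibenzyl with the B2 PMB ether and the 3-fluoro-4-nitrophenyl ring C
Conditions: H2 (5 bar), RhCl(PPh3)3 (cat.), THF/t-BuOH, 40 °C
Reagents that add atoms: none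
Why: Homogeneous hydrogenation with RhCl(PPh3)3 saturates the disubstituted alkene without reducing the nitro group, cleaving the benzylic ethers or touching the C–F bond, and uses no nucleophile that could displace fluoride.

Step 16
Reactants: 23 bibenzyl B2 PMB ether
Product: 24 open-chain B2 phenol (cyclisation precursor: 3-fluoro-4-nitrophenyl ring C, (S)-C7 TBS ether, three benzyl ethers)
Conditions: DDQ (1.3 equiv), CH2Cl2/aq. Na2HPO4–NaH2PO4 (pH 7), 0 °C to rt
Reagents that add atoms: none
Why: Oxidative cleavage of the PMB ether by DDQ (hydride abstraction, then hemiacetal collapse) releases the B2 phenol as the only free hydroxyl under neutral conditions, so the phenol is not ionised and cannot cyclise prematurely.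

Step 17
Reactants: 24 open-chain B2 phenol
Product: 25 nitro macrocycle (18-membered ring; nitro group at position 6 of ring C; (S)-C7 TBS ether; three benzyl ethers)
Conditions: K2CO3 (5 equiv), DMF (0.003 M), argon, rt to 45 °C
Reagents that add atoms: none
Why: Carbonate ionises the B2 phenol, the phenoxide adds to C1 of ring C to give a Meisenheimer complex whose charge is taken up by the ortho nitro group at position 6, and loss of fluoride completes the addition–elimination (SNAr). The closest known reaction type is the macrocyclising etherification of phenoxides with ortho-fluoronitroarenes used for cyclic diaryl ether peptides. The 18-membered ring closes by end-to-end intramolecular O-arylation, from the B2 oxygen to C1 of ring C, with the new ether oxygen inside the ring. No stereocentre is formed and the remote, silylated (S)-C7 is not affected; if the nitro-bearing ring rotates slowly, both rotamers converge once the nitro group is removed. The step needs O-arylation by B2 alone and closure in preference to oligomerisation: the first is secured because every other hydroxyl is benzylated or silylated, the second by high dilution. Attack is on an sp2 carbon with a single ortho neighbour near room temperature, so the two ortho substituents of the phenoxide should be tolerated.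

Step 18
Reactants: 25 nitro macrocycle
Product: 26 amino macrocycle (NH2 at position 6 of ring C)
Conditions: Fe powder, NH4Cl, EtOH/THF/H2O, 70 °C
Reagents that add atoms: none
Why: Iron-mediated (Béchamp-type) reduction of the nitro group to the aniline in buffered aqueous ethanol, which unlike catalytic hydrogenation leaves the benzyl ethers, the silyl ether and the diaryl ethers intact.

Step 19
Reactants: 26 amino macrocycle
Product: 28 macrocyclic (S)-C7 TBS ether tri-O-benzyl ether (ring C unsubstituted at position 6), via arenediazonium hydroxide 27 (not isolated)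
Conditions: t-BuONO (3 equiv), DMF, 60 °C
Reagents that add atoms: tert-butyl nitrite, CC(C)(C)ON=O (outer nitrogen and oxygen of 27)
Why: Reductive deamination (hydrodediazoniation): the alkyl nitrite diazotises the aniline without acid and the diazonium species loses N2 to an aryl radical that abstracts hydrogen from DMF; both ortho positions of ring B are substituted, so radical cyclisation to a dibenzofuran is blocked.

Step 20
Reactants: 28 macrocyclic TBS ether tri-O-benzyl ether
Product: 29 macrocyclic (S)-C7 carbinol tri-O-benzyl ether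
Conditions: Bu4NF, THF, 0 °C to rt
Reagents that add atoms: none
Why: Fluoride-mediated cleavage of the secondary silyl ether under basic conditions that cannot ionise the benzylic C7–O bond, so the (S) configuration is retained.

Step 21
Reactants: 29 macrocyclic carbinol tri-O-benzyl ether
Product: 30 CNP0356934.1 (target)
Conditions: H2 (1 atm), 10% Pd/C, EtOAc, rt
Reagents that add atoms: none
Why: Hydrogenolysis of the three aryl benzyl ethers over Pd/C in a neutral medium, where O-benzyl cleavage should be much faster than cleavage of the secondary benzylic C7–OH bond; the diaryl ethers are stable.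

**Compound list**

1 | methyl gallate | COC(=O)c1cc(O)c(O)c(O)c1 | starting material
2 | methyl 3,4-bis(benzyloxy)-5-hydroxybenzoate | COC(=O)c1cc(O)c(OCc2ccccc2)c(OCc2ccccc2)c1 | intermediate
3 | 4-fluorobenzaldehyde | O=Cc1ccc(F)cc1 | starting material
4 | methyl 3,4-bis(benzyloxy)-5-(4-formylphenoxy)benzoate | COC(=O)c1cc(Oc2ccc(C=O)cc2)c(OCc2ccccc2)c(OCc2ccccc2)c1 | intermediate
5 | 2,3-dihydroxybenzaldehyde | O=Cc1cccc(O)c1O | starting material
6 | disodium 3-formylbenzene-1,2-diolate | [Na+].[Na+].[O-]c1cccc(C=O)c1[O-] | intermediate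
7 | 3-(benzyloxy)-2-hydroxybenzaldehyde | O=Cc1cccc(OCc2ccccc2)c1O | intermediate
8 | 3-(benzyloxy)-2-(4-methoxybenzyloxy)benzaldehyde | O=Cc1cccc(OCc2ccccc2)c1OCc1ccc(OC)cc1 | intermediate
9 | [3-(benzyloxy)-2-(4-methoxybenzyloxy)phenyl]methanol | OCc1cccc(OCc2ccccc2)c1OCc1ccc(OC)cc1 | intermediate
10 | 3-(benzyloxy)-2-(4-methoxybenzyloxy)benzyl methanesulfonate | CS(=O)(=O)OCc1cccc(OCc2ccccc2)c1OCc1ccc(OC)cc1 | intermediate
11 | 1-(benzyloxy)-3-(chloromethyl)-2-(4-methoxybenzyloxy)benzene | ClCc1cccc(OCc2ccccc2)c1OCc1ccc(OC)cc1 | intermediate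
12 | [3-(benzyloxy)-2-(4-methoxybenzyloxy)benzyl]zinc chloride | Cl[Zn]Cc1cccc(OCc2ccccc2)c1OCc1ccc(OC)cc1 | intermediate
13 | racemic C7 carbinol (methyl ester, B2 PMB ether) | COC(=O)c1cc(Oc2ccc(C(O)Cc3cccc(OCc4ccccc4)c3OCc3ccc(OC)cc3)cc2)c(OCc2ccccc2)c(OCc2ccccc2)c1 | intermediate
14 | C7 ketone (deoxybenzoin, methyl ester, B2 PMB ether) | COC(=O)c1cc(Oc2ccc(C(=O)Cc3cccc(OCc4ccccc4)c3OCc3ccc(OC)cc3)cc2)c(OCc2ccccc2)c(OCc2ccccc2)c1 | intermediate
15 | (S)-C7 carbinol (methyl ester, B2 PMB ether) | COC(=O)c1cc(Oc2ccc([C@@H](O)Cc3cccc(OCc4ccccc4)c3OCc3ccc(OC)cc3)cc2)c(OCc2ccccc2)c(OCc2ccccc2)c1 | intermediate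
16 | (S)-C7 TBS ether, methyl ester | COC(=O)c1cc(Oc2ccc([C@@H](O[Si](C)(C)C(C)(C)C)Cc3cccc(OCc4ccccc4)c3OCc3ccc(OC)cc3)cc2)c(OCc2ccccc2)c(OCc2ccccc2)c1 | intermediate
17 | (S)-C7 TBS ether, ring D benzylic alcohol | OCc1cc(Oc2ccc([C@@H](O[Si](C)(C)C(C)(C)C)Cc3cccc(OCc4ccccc4)c3OCc3ccc(OC)cc3)cc2)c(OCc2ccccc2)c(OCc2ccccc2)c1 | intermediate
18 | (S)-C7 TBS ether, ring D aldehyde | O=Cc1cc(Oc2ccc([C@@H](O[Si](C)(C)C(C)(C)C)Cc3cccc(OCc4ccccc4)c3OCc3ccc(OC)cc3)cc2)c(OCc2ccccc2)c(OCc2ccccc2)c1 | intermediate
19 | 4-(bromomethyl)-2-fluoro-1-nitrobenzene | BrCc1ccc([N+](=O)[O-])c(F)c1 | starting material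
20 | (3-fluoro-4-nitrobenzyl)triphenylphosphonium bromide | [Br-].[O-][N+](=O)c1ccc(C[P+](c2ccccc2)(c2ccccc2)c2ccccc2)cc1F | intermediate
21 | (3-fluoro-4-nitrobenzylidene)triphenylphosphorane | [O-][N+](=O)c1ccc(C=P(c2ccccc2)(c2ccccc2)c2ccccc2)cc1F | intermediate
22 | nitrostilbene, E/Z mixture (B2 PMB ether, (S)-C7 TBS ether) | Fc1cc(ccc1[N+](=O)[O-])C=Cc1cc(OCc2ccccc2)c(OCc2ccccc2)c(c1)Oc1ccc(cc1)[C@@H](O[Si](C)(C)C(C)(C)C)Cc1cccc(OCc2ccccc2)c1OCc1ccc(OC)cc1 | intermediate
23 | bibenzyl (B2 PMB ether, (S)-C7 TBS ether) | Fc1cc(ccc1[N+](=O)[O-])CCc1cc(OCc2ccccc2)c(OCc2ccccc2)c(c1)Oc1ccc(cc1)[C@@H](O[Si](C)(C)C(C)(C)C)Cc1cccc(OCc2ccccc2)c1OCc1ccc(OC)cc1 | intermediate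
24 | open-chain B2 phenol, cyclisation precursor | Fc1cc(ccc1[N+](=O)[O-])CCc1cc(OCc2ccccc2)c(OCc2ccccc2)c(c1)Oc1ccc(cc1)[C@@H](O[Si](C)(C)C(C)(C)C)Cc1cccc(OCc2ccccc2)c1O | intermediate
25 | nitro macrocycle | O(Cc3ccccc3)c1cc2cc(c1OCc3ccccc3)Oc1ccc(cc1)[C@@H](O[Si](C)(C)C(C)(C)C)Cc1cccc(OCc3ccccc3)c1Oc1cc(ccc1[N+](=O)[O-])CC2 | intermediate
26 | amino macrocycle | O(Cc3ccccc3)c1cc2cc(c1OCc3ccccc3)Oc1ccc(cc1)[C@@H](O[Si](C)(C)C(C)(C)C)Cc1cccc(OCc3ccccc3)c1Oc1cc(ccc1N)CC2 | intermediate
27 | macrocyclic arenediazonium hydroxide | O(Cc3ccccc3)c1cc2cc(c1OCc3ccccc3)Oc1ccc(cc1)[C@@H](O[Si](C)(C)C(C)(C)C)Cc1cccc(OCc3ccccc3)c1Oc1cc(ccc1[N+]#N)CC2.[OH-] | intermediate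
28 | macrocyclic (S)-C7 TBS ether tri-O-benzyl ether | O(Cc3ccccc3)c1cc2cc(c1OCc3ccccc3)Oc1ccc(cc1)[C@@H](O[Si](C)(C)C(C)(C)C)Cc1cccc(OCc3ccccc3)c1Oc1cccc(c1)CC2 | intermediate
29 | macrocyclic (S)-C7 carbinol tri-O-benzyl ether | O(Cc3ccccc3)c1cc2cc(c1OCc3ccccc3)Oc1ccc(cc1)[C@@H](O)Cc1cccc(OCc3ccccc3)c1Oc1cccc(c1)CC2 | intermediate
30 | CNP0356934.1 | Oc1cc2cc(c1O)Oc1ccc(cc1)[C@@H](O)Cc1cccc(O)c1Oc1cccc(c1)CC2 | target

**Step count**

Total: 21 steps. Longest linear sequence: 18 steps, from 2,3-dihydroxybenzaldehyde (steps 3 to 12 and 14 to 21).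

**Steps most likely to fail**

Step 17 (macrocyclisation). Intermolecular O-arylation leading to oligomers may outrun ring closure. Alternatively, the doubly ortho-substituted phenoxide may attack so slowly that base-induced degradation at the benzylic position para to the nitro group takes over. The fallback forms the same B2–O–C1 bond by copper catalysis on a ring C bromide that carries no nitro group. It sets out from aldehyde 18. Deprotonation of commercial (3-bromobenzyl)triphenylphosphonium bromide with KOtBu in THF at 0 °C gives (3-bromobenzylidene)triphenylphosphorane F1, which with 18 should give the bromostilbene F2. Hydrogenation over RhCl(PPh3)3 as in step 15 should give the bromobibenzyl F3, and DDQ as in step 16 should give the bromo phenol F4. Ullmann etherification of F4 (CuI, picolinic acid, K3PO4, DMSO, 90 °C, slow addition to high dilution) would close the 18-membered ring and give 28 directly. The route is rejoined at 28, and steps 18 and 19 are then not needed.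

Step 19 (removal of the amino group). The aryl radical formed on loss of N2 may undergo intramolecular hydrogen-atom transfer or coupling faster than it abstracts hydrogen from DMF, and diazotisation may be incomplete. The fallback sets out from amine 26. Diazotisation in the presence of iodine (t-BuONO, I2, MeCN, rt, through diazonium 27) should give the macrocyclic aryl iodide F5, because iodine traps the radical far faster than any rearrangement. Palladium-catalysed formate reduction (Pd(OAc)2, PPh3, HCO2H, Et3N, DMF, 60 °C) then removes the iodine by a two-electron pathway that leaves the benzyl ethers alone. The route is rejoined at 28.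

Step 21 (final hydrogenolysis). Over-reduction, that is hydrogenolysis of the benzylic C7–O bond, may compete with O-debenzylation once the free carbinol is exposed on the catalyst. The fallback reverses the last two operations and sets out from 28, leaving out step 20. Hydrogenolysis of the benzyl ethers with the silyl ether still in place (H2, Pd/C, EtOAc) should give the macrocyclic triphenol TBS ether F6, the silyl group shielding the C7–O bond. Desilylation with HF·pyridine in THF/pyridine at 0 °C then gives the target, so the route is rejoined at 30.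

**Further compounds**

F1 | step 17 | (3-bromobenzylidene)triphenylphosphorane | Brc1cccc(C=P(c2ccccc2)(c2ccccc2)c2ccccc2)c1
F2 | step 17 | bromostilbene, E/Z mixture (3-bromophenyl ring C, B2 PMB ether, (S)-C7 TBS ether) | Brc1cccc(C=Cc2cc(OCc3ccccc3)c(OCc3ccccc3)c(c2)Oc2ccc(cc2)[C@@H](O[Si](C)(C)C(C)(C)C)Cc2cccc(OCc3ccccc3)c2OCc2ccc(OC)cc2)c1
F3 | step 17 | bromobibenzyl (B2 PMB ether, (S)-C7 TBS ether) | Brc1cccc(CCc2cc(OCc3ccccc3)c(OCc3ccccc3)c(c2)Oc2ccc(cc2)[C@@H](O[Si](C)(C)C(C)(C)C)Cc2cccc(OCc3ccccc3)c2OCc2ccc(OC)cc2)c1
F4 | step 17 | bromobibenzyl B2 phenol ((S)-C7 TBS ether) | Brc1cccc(CCc2cc(OCc3ccccc3)c(OCc3ccccc3)c(c2)Oc2ccc(cc2)[C@@H](O[Si](C)(C)C(C)(C)C)Cc2cccc(OCc3ccccc3)c2O)c1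
F5 | step 19 | macrocyclic aryl iodide (iodine at position 6 of ring C, (S)-C7 TBS ether, tri-O-benzyl) | O(Cc3ccccc3)c1cc2cc(c1OCc3ccccc3)Oc1ccc(cc1)[C@@H](O[Si](C)(C)C(C)(C)C)Cc1cccc(OCc3ccccc3)c1Oc1cc(ccc1I)CC2
F6 | step 21 | macrocyclic triphenol (S)-C7 TBS ether | Oc1cc2cc(c1O)Oc1ccc(cc1)[C@@H](O[Si](C)(C)C(C)(C)C)Cc1cccc(O)c1Oc1cccc(c1)CC2
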